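I reckoned a race.

    Q + J → D + L (k1 = 16.4 L mol⁻¹ s⁻¹)
    Q + D → L + D, rate k2*[D]*[Q] (k2 = 22.9 L mol⁻¹ s⁻¹)
    D + Z → D.Z (k3 = 127 L mol⁻¹ s⁻¹)
    E + Q → E.Q (k4 = 0.571 L mol⁻¹ s⁻¹)

Q 10 mM (fed, over 20 s); Z 0.300 mM; E 3.00 mM; J 0.23 mM; time 1.5 min; the fed solution adds 0.20 times the starting volume

- whether the average number of monomer units in a chain (chains begun, living or dead) reaches 5.0 by 1.5 min (no / yes)
- average number of monomer units in a chain (chains begun, living or dead) at 1.5 min

- charges are per starting volume, the dose included; the dosed solution carries all of it
- the average divides the monomer in chains by the number of chains begun, living and dead together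
- run time (flask): 1.5 min

- First I let step 2 run by itself, with each living end D present from the start and Q at its whole charge. Counting the unit from step 1, that gave a chain of 21.6 units by 1.5 min.
- Then I added step 3. An end grows at k2[Q] and is captured at k3[Z], so I took n, the units an end adds before Z captures it, as growth rate over capture rate (the kinetic chain length): 6.01. The feed's dilution cancels in this ratio.
- Unchecked growth reaches n at the crossing time 1/(k3[Z]), here 0.437 min. Before it the clock sets the length, and after it capture does. The run is longer than that, so I reckoned on capture, and the length fell to 7.01.
- Last came the rest. Step 4 runs E down against a larger charge of Q. With Q held at its charge, E has a half-life of 2.02 min, longer than the run, so I reckoned on less than half of E reacting, which is under 15.0 % of the Q charged, and I left step 4 out. I also left out the slow start under the feed and the fall of Z, which lengthens n. Set against the 5.0 wanted, my answer was yes.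
- The forecast said yes and 6.2, within 5.6 to 6.9, on the grounds that “Z slightly exceeds J but kills the living ends only gradually”. My figure stood just above its range.
- The simulation gave yes and 6.61, inside the forecast's range, and the flask passed 5.0 at 0.933 min.
- The time given held this flask's length down. At 1.50 min D stood at 0.0466 mM against D.Z at 0.145 mM, so 24.3 % of those ends were still uncaptured. With Q at 76 % and Z at 42 % of their charges, n had become 10.9, and giving each uncaptured end that many units took 6.61 to 9.27. The same flask run to 15.0 min gave 9.69.

The numbers of this flask are invented, and the outcome is calculated.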